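**Assumption:** the target has no stereocentre (it is achiral), so "single enantiomer" requires no stereocontrol; the route only has to deliver the constitution shown.

## Retrosynthetic overview
1. Target 14 ⇒ depside aldehyde 13: the CO2H is carried as CHO (oxidised last) and the 2'-OH as OMe (unmasked by chelation-controlled BCl3 cleavage).
2. Key disconnection: the aryl–C(=O) bond of the depside ester. Aryl iodide 6 (acceptor carbon) is joined to an aryloxycarbonyl-anion (d1) equivalent, aryl formate 10, whose formyl carbon is normally an acceptor too.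
3. 6 ⇐ iodination of the C2-symmetric 2-chloro-1,3-dimethoxy-5-propylbenzene 5 ⇐ directed ortho-metalation/chlorination of 3 ⇐ Kumada coupling of 1 with 2.
4. 10 ⇐ O-formylation of 2,4-dihydroxy-6-pentylbenzaldehyde 9 ⇐ Vilsmeier formylation of olivetol 7.
5. Rings: both benzene rings are bought intact (1 and 7); no ring is formed.

## Route

**Step 1**
Reactants: 1 1-bromo-3,5-dimethoxybenzene; 2 n-propylmagnesium bromide
Product: 3 1,3-dimethoxy-5-propylbenzene
Conditions: 2 (1.3 equiv), NiCl2(dppp) (2 mol%), THF, 0 °C → 50 °C
Reagents that add atoms: none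
Why: Kumada–Corriu cross-coupling; Ni/dppp couples primary alkyl Grignard reagents with aryl bromides with negligible β-hydride isomerisation, and the methyl ethers are inert.

**Step 2**
Reactants: 3 1,3-dimethoxy-5-propylbenzene
Product: 5 2-chloro-1,3-dimethoxy-5-propylbenzene, via aryllithium 4 (not isolated)
Conditions: n-BuLi (1.2 equiv), THF, 0 °C → rt, 2 h; then C2Cl6 (1.3 equiv), −78 °C → rt
Reagents that add atoms: hexachloroethane, ClC(Cl)(Cl)C(Cl)(Cl)Cl
Why: Directed ortho-metalation; the C–H flanked by both OMe groups is lithiated selectively, and the aryllithium takes Cl+ from hexachloroethane, fixing the chlorine between the two oxygens without any regiochemical ambiguity.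

**Step 3**
Reactants: 5 2-chloro-1,3-dimethoxy-5-propylbenzene
Product: 6 2-chloro-4-iodo-1,3-dimethoxy-5-propylbenzene
Conditions: NIS (1.05 equiv), TFA (0.3 equiv), MeCN, rt, dark
Reagents that add atoms: N-iodosuccinimide, O=C1CCC(=O)N1I
Why: Electrophilic aromatic iodination; the two free ring positions of 5 are equivalent by symmetry and each is ortho/para to OMe, so only one mono-iodide can form, and the first iodine deactivates the ring against a second.

**Step 4**
Reactants: 7 olivetol (5-pentylbenzene-1,3-diol)
Product: 9 2,4-dihydroxy-6-pentylbenzaldehyde, via iminium salt 8 (not isolated)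
Conditions: POCl3 (1.2 equiv), DMF, 0 °C → rt; then H2O, 50 °C
Reagents that add atoms: N,N-dimethylformamide, CN(C)C=O; water, O
Why: Vilsmeier–Haack formylation; 5-alkylresorcinols are attacked at C4 (para to one OH, ortho to the other), and hydrolysis of the aryl iminium salt gives the aldehyde.

**Step 5**
Reactants: 9 2,4-dihydroxy-6-pentylbenzaldehyde
Product: 10 4-formyl-3-hydroxy-5-pentylphenyl formate
Conditions: HCO2H/Ac2O (premixed at 60 °C, 1.3 equiv AcOCHO), NaOAc (0.2 equiv), THF, 0 °C → rt; short silica plug, store cold under Ar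
Reagents that add atoms: acetic formic anhydride, CC(=O)OC=O (made in the flask from formic acid, O=CO, and acetic anhydride, CC(=O)OC(C)=O)
Why: O-formylation by a mixed anhydride at its more electrophilic formyl carbonyl; the 2-OH is hydrogen-bonded to the aldehyde, so the free 4-OH reacts (any 2-O-formate would be stripped by base in step 6 and is harmless).

**Step 6 (key step)**
Reactants: 6 2-chloro-4-iodo-1,3-dimethoxy-5-propylbenzene; 10 4-formyl-3-hydroxy-5-pentylphenyl formate
Product: 11 4-formyl-3-hydroxy-5-pentylphenyl 3-chloro-2,4-dimethoxy-6-propylbenzoate, via phenol 9 (not isolated)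
Conditions: 10 (1.5 equiv), Pd(OAc)2 (5 mol%), Xantphos (10 mol%), NEt3 (2 equiv), toluene, 80 °C, sealed tube
Reagents that add atoms: none
Why: Pd-catalysed aryloxycarbonylation of an aryl iodide with an aryl formate used as an aryloxycarbonyl-anion equivalent: NEt3 unmasks 10 into CO and the 4-phenoxide of 9 at the metal, the Ar–Pd–I from 6 (C–I reacts, C–Cl does not) takes up the one-carbon unit, and the more acidic, non-chelated 4-phenoxide closes the ester, so the formyl carbon of 10 ends up bonded to the former C–I carbon and the depside is made by C–C bond formation.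

**Step 7**
Reactants: 11 4-formyl-3-hydroxy-5-pentylphenyl 3-chloro-2,4-dimethoxy-6-propylbenzoate
Product: 13 4-formyl-3-hydroxy-5-pentylphenyl 3-chloro-2-hydroxy-4-methoxy-6-propylbenzoate, via boron chelate 12 (not isolated)
Conditions: BCl3 (1 M in CH2Cl2, 3 equiv), CH2Cl2, −78 → 0 °C; then H2O
Reagents that add atoms: none
Why: Chelation-controlled Lewis-acid ether cleavage; BCl3 bound to the ester carbonyl cleaves only the ortho OMe (also the more hindered one, between Cl and C=O) through a six-membered chelate, leaving the 4'-OMe, the aryl ester, the aldehyde and the C–Cl bond intact.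

**Step 8**
Reactants: 13 4-formyl-3-hydroxy-5-pentylphenyl 3-chloro-2-hydroxy-4-methoxy-6-propylbenzoate
Product: 14 4-[(3-chloro-2-hydroxy-4-methoxy-6-propylbenzoyl)oxy]-2-hydroxy-6-pentylbenzoic acid (target)
Conditions: NaClO2 (3 equiv), NaH2PO4 (3 equiv), 2-methyl-2-butene (20 equiv), t-BuOH/THF/H2O, 0 °C → rt
Reagents that add atoms: sodium chlorite, [Na+].[O-]Cl=O
Why: Pinnick (Lindgren) oxidation; chlorous acid converts the salicylaldehyde into the salicylic acid under mildly acidic conditions that do not hydrolyse the depside ester, while 2-methyl-2-butene removes HOCl before it can chlorinate the activated rings.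

## Compound list
1 | 1-bromo-3,5-dimethoxybenzene | COc1cc(Br)cc(OC)c1 | starting material
2 | n-propylmagnesium bromide | CCC[Mg]Br | starting material
3 | 1,3-dimethoxy-5-propylbenzene | CCCc1cc(OC)cc(OC)c1 | intermediate
4 | (2,6-dimethoxy-4-propylphenyl)lithium | [Li]c1c(OC)cc(CCC)cc1OC | intermediate
5 | 2-chloro-1,3-dimethoxy-5-propylbenzene | CCCc1cc(OC)c(Cl)c(OC)c1 | intermediate
6 | 2-chloro-4-iodo-1,3-dimethoxy-5-propylbenzene | CCCc1cc(OC)c(Cl)c(OC)c1I | intermediate
7 | olivetol (5-pentylbenzene-1,3-diol) | CCCCCc1cc(O)cc(O)c1 | starting material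
8 | [(2,4-dihydroxy-6-pentylphenyl)methylidene]dimethylammonium chloride | CCCCCc1cc(O)cc(O)c1C=[N+](C)C.[Cl-] | intermediate
9 | 2,4-dihydroxy-6-pentylbenzaldehyde | CCCCCc1cc(O)cc(O)c1C=O | intermediate
10 | 4-formyl-3-hydroxy-5-pentylphenyl formate | CCCCCc1cc(OC=O)cc(O)c1C=O | intermediate
11 | 4-formyl-3-hydroxy-5-pentylphenyl 3-chloro-2,4-dimethoxy-6-propylbenzoate | CCCCCc1cc(OC(=O)c2c(CCC)cc(OC)c(Cl)c2OC)cc(O)c1C=O | intermediate
12 | 3-[(dichloroboranyl)oxy]-4-formyl-5-pentylphenyl 3-chloro-2-[(dichloroboranyl)oxy]-4-methoxy-6-propylbenzoate | CCCCCc1cc(OC(=O)c2c(CCC)cc(OC)c(Cl)c2OB(Cl)Cl)cc(OB(Cl)Cl)c1C=O | intermediate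
13 | 4-formyl-3-hydroxy-5-pentylphenyl 3-chloro-2-hydroxy-4-methoxy-6-propylbenzoate | CCCCCc1cc(OC(=O)c2c(CCC)cc(OC)c(Cl)c2O)cc(O)c1C=O | intermediate
14 | 4-[(3-chloro-2-hydroxy-4-methoxy-6-propylbenzoyl)oxy]-2-hydroxy-6-pentylbenzoic acid | CCCCCc1cc(OC(=O)c2c(CCC)cc(OC)c(Cl)c2O)cc(O)c1C(=O)O | target

## Step count and risk
Total steps: 8. Longest linear sequence: 6 (steps 1, 2, 3, 6, 7, 8); steps 4 and 5 form the convergent branch.

**Step 6 (most likely to fail).** The iodide is di-ortho-substituted, the phenoxide is a weak nucleophile, and CO release from the formate must keep pace with the catalyst. The fallback sets out from 6 and delivers the one-carbon unit as a pre-formed alkoxycarbonyl nucleophile instead. Pd(TFA)2/dppp-catalysed decarboxylative coupling of 6 with potassium methyl oxalate (NMP, 150 °C) gives methyl 3-chloro-2,4-dimethoxy-6-propylbenzoate F1. KOH in DMSO/H2O at 100 °C hydrolyses this hindered ester to 3-chloro-2,4-dimethoxy-6-propylbenzoic acid F2. F2 is then esterified with phenol 9 through the trifluoroacetic mixed anhydride (TFAA, toluene, rt; the chelated 2-OH of 9 stays free), and the route is rejoined at 11.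

**Step 7.** BCl3 could cleave the wrong ether, stall, or attack the depside ester. The fallback sets out from 11 and gives up selective cleavage: BBr3 (CH2Cl2, −78 → 0 °C) removes both methyl groups to give 4-formyl-3-hydroxy-5-pentylphenyl 3-chloro-2,4-dihydroxy-6-propylbenzoate F3. Of its three phenols only the 4'-OH is not hydrogen-bonded to a carbonyl, so TMSCHN2 (1.1 equiv, toluene/MeOH, 0 °C) methylates that one alone, and the route is rejoined at 13.

**Step 5.** The formate of a para-formylphenol is hydrolytically labile and may not survive isolation. The fallback sets out from 9 (together with 6) and omits the formate: a three-component carbonylative esterification of 6 with free phenol 9 under CO gas (1 atm), Pd(OAc)2/Xantphos, NEt3, toluene, 80 °C, rejoins the route at 11; no new compound is made (F0).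

## Further compounds
F1 | step 6 | methyl 3-chloro-2,4-dimethoxy-6-propylbenzoate | CCCc1cc(OC)c(Cl)c(OC)c1C(=O)OC
F2 | step 6 | 3-chloro-2,4-dimethoxy-6-propylbenzoic acid | CCCc1cc(OC)c(Cl)c(OC)c1C(=O)O
F3 | step 7 | 4-formyl-3-hydroxy-5-pentylphenyl 3-chloro-2,4-dihydroxy-6-propylbenzoate | CCCCCc1cc(OC(=O)c2c(CCC)cc(O)c(Cl)c2O)cc(O)c1C=O
F0 | step 5 | none | none
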